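**Retrosynthetic overview**
1. The butenolide is attached last: C12–C13 by B-alkyl Suzuki coupling of a C9 vinyl carbinol with 3-bromofuran-2(5H)-one; C9–C11 by equatorial vinyl addition to a 9-ketone; 6β-OAc from α-face hydride reduction of a 6-ketone.
2. Rings A and B (decalin-6,9-dione) come together from the monocyclic keto aldehyde 15 in a Lewis-acid cascade: Prins closure of ring B (C5–C6), 1,2-shift of C3 from C5 to C4 that turns the cyclopentane (C10, C1, C2, C3, C5) into six-membered ring A, then hydride shift to the C6 ketone.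
3. Enabling feature: the gem-dimethyl carbon C4 of ring A is bonded to ring-fusion carbon C5, which carries the oxygenated C6 of ring B; a C4 cation beside quaternary C5 can take over C3, and the C6 oxygen quenches the resulting C5 cation as a ketone, which makes C5 and C8 epimerisable to the trans-decalin with equatorial C8 methyl.
4. 15 comes from (+)-3-carene, whose ten carbons become C1–C5, C18, C19, C10, C9 and C8; its gem-dimethylcyclopropane is a masked isopropylidene and directs the C10 methylation, the only stereocentre carried through the cascade.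
5. Ring order: cyclopentane (aldol) → ring B and ring A together (key step) → butenolide coupled on.

Key step: step 8

Assumption: commercial (+)-3-carene is the (1S,6R) enantiomer and 3-bromofuran-2(5H)-one is purchasable; labdane numbering (C1–C20) is used for all intermediates.

**Step 1**
Reactants: 1 (+)-3-carene
Product: 3 2-[(1R,3S)-2,2-dimethyl-3-(2-oxopropyl)cyclopropyl]acetaldehyde, via carene ozonide 2 (not isolated)
Conditions: O3, CH2Cl2, −78 °C; then Me2S, −78 °C → rt
Reagents that add atoms: ozone, [O-][O+]=O
Why: Ozonolysis cleaves the only alkene while the cyclopropane is inert, so both cyclopropane stereocentres are kept.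

**Step 2**
Reactants: 3 2-[(1R,3S)-2,2-dimethyl-3-(2-oxopropyl)cyclopropyl]acetaldehyde
Product: 5 1-[(1S,5R)-6,6-dimethylbicyclo[3.1.0]hex-2-en-2-yl]ethan-1-one, via aldol adduct 4 (not isolated)
Conditions: KOH (aq, cat.), MeOH, 0 °C → rt
Reagents that add atoms: none
Why: Intramolecular aldol condensation in which the enolate of the ketone α-CH2 adds to the more electrophilic aldehyde (five-membered ring, as in 6-oxoheptanal → 1-acetylcyclopentene) and the aldol dehydrates to the conjugated enone; the cyclopropane stereocentres are not enolisable.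

**Step 3**
Reactants: 5 1-[(1S,5R)-6,6-dimethylbicyclo[3.1.0]hex-2-en-2-yl]ethan-1-one
Product: 7 1-[(1S,2S,5R)-2,6,6-trimethylbicyclo[3.1.0]hexan-2-yl]ethan-1-one, via lithium enolate 6 (not isolated)
Conditions: Li (2 equiv), t-BuOH (1 equiv), NH3(l)/THF, −78 °C; then MeI, −78 → −33 °C
Reagents that add atoms: methyl iodide, CI
Why: Dissolving-metal reductive alkylation of the enone gives the regiodefined enolate 6, which is methylated on the face opposite the gem-dimethylcyclopropane (its endo methyl shields the syn face), setting the quaternary C10 stereocentre of the target.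

**Step 4**
Reactants: 7 1-[(1S,2S,5R)-2,6,6-trimethylbicyclo[3.1.0]hexan-2-yl]ethan-1-one
Product: 9 1-[(1S)-1-methyl-2-(propan-2-ylidene)cyclopentyl]ethan-1-one, via tertiary bromide 8 (not isolated)
Conditions: HBr (33% in AcOH), CH2Cl2, 0 °C; concentrate; then LiBr, Li2CO3, DMF, 100 °C
Reagents that add atoms: none
Why: Markovnikov hydrobromination of the gem-dimethylcyclopropane (proton to the less hindered CH carbon remote from the quaternary centre, bromide to the tertiary carbon, ionisation on this side assisted by the cis acetyl oxygen) followed by E1-type Zaitsev dehydrobromination should give the tetrasubstituted alkene; C10 has no α-hydrogen and is untouched.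

**Step 5**
Reactants: 9 1-[(1S)-1-methyl-2-(propan-2-ylidene)cyclopentyl]ethan-1-one
Product: 11 1-[(1S)-1-methyl-2-(propan-2-ylidene)cyclopentyl]pent-4-en-1-one, via lithium enolate 10 (not isolated)
Conditions: LDA, THF, −78 °C; then allyl bromide, −78 → 0 °C
Reagents that add atoms: allyl bromide, C=CCBr
Why: Kinetic lithium enolate alkylation at the acetyl methyl, the only enolisable position because the other α-carbon is quaternary.

**Step 6**
Reactants: 11 1-[(1S)-1-methyl-2-(propan-2-ylidene)cyclopentyl]pent-4-en-1-one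
Product: 13 2-methyl-1-[(1S)-1-methyl-2-(propan-2-ylidene)cyclopentyl]pent-4-en-1-one (C2 epimers), via lithium enolate 12 (not isolated)
Conditions: LDA, THF, −78 °C; then MeI, −78 → 0 °C
Reagents that add atoms: methyl iodide, CI
Why: Second enolate alkylation at the same α-carbon (C8); the new centre forms as a mixture, which is harmless because it is equilibrated in step 9.

**Step 7**
Reactants: 13 2-methyl-1-[(1S)-1-methyl-2-(propan-2-ylidene)cyclopentyl]pent-4-en-1-one
Product: 15 3-methyl-4-[(1S)-1-methyl-2-(propan-2-ylidene)cyclopentyl]-4-oxobutanal (C3 epimers), via vicinal diol 14 (not isolated)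
Conditions: OsO4 (cat.), NaIO4, 2,6-lutidine, dioxane/H2O, rt
Reagents that add atoms: osmium tetroxide (catalytic oxygen-transfer agent), O=[Os](=O)(=O)=O; sodium periodate (stoichiometric oxygen source), [Na+].[O-]I(=O)(=O)=O
Why: Lemieux–Johnson oxidation, in which the monosubstituted alkene should be dihydroxylated far faster than the tetrasubstituted alkene flanked by a quaternary carbon, and periodate cleaves the diol to the aldehyde.

**Step 8**
Reactants: 15 3-methyl-4-[(1S)-1-methyl-2-(propan-2-ylidene)cyclopentyl]-4-oxobutanal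
Product: 16 (4aS)-3,4a,8,8-tetramethyloctahydronaphthalene-1,4-dione (C3/C8a epimers)
Conditions: SnCl4 (1.1 equiv), CH2Cl2, −78 °C → rt; H2O quench
Reagents that add atoms: none
Why: Proposed new method: SnCl4 activates the aldehyde, C5 of the tetrasubstituted alkene attacks C6 (Prins/carbonyl-ene mode, 6-exo closure of ring B through a chair with the alkene exocyclic), the tertiary C4 cation formed next to quaternary C5 takes over ring bond C3 by 1,2-shift, and the tertiary C5 cation is quenched by 1,2-hydride shift from the stannyloxy-bearing C6 (semipinacol) to give the C6 ketone. The closest known reactions are the carbonyl-ene cyclisation of citronellal-type aldehydes, Prins–pinacol cascades and cyclopentylcarbinyl-to-cyclohexyl Wagner–Meerwein shifts; their combination on an alkylidenecyclopentane keto aldehyde is not known. Ring B closes by C5–C6 bond formation, and ring A arises by ring expansion of the cyclopentane (C10, C1, C2, C3, C5), with bond C3–C5 replaced by C3–C4. C10 is carried through unchanged, whereas C5 (from the hydride shift) and C8 emerge unselectively; both are α to a ketone, so substrate-controlled equilibration in step 9 fixes them. The step needs C3 to migrate rather than C6 or C10 and the ene-type proton loss not to be terminal: only C3 migration relieves cyclopentane strain, avoids a bridgehead cation (C10) or a seven-membered ring (C6) and ends in an irreversible ketone, while an isopropenyl ene product or tertiary chloride should be re-ionised by the HCl/SnCl4 present to the same C4 cation. The aldehyde should react in preference to the neopentyl C9 ketone, and furan formation from the 1,4-dicarbonyl should be slow under anhydrous Lewis acid at low temperature.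

**Step 9**
Reactants: 16 (4aS)-3,4a,8,8-tetramethyloctahydronaphthalene-1,4-dione (C3/C8a epimers)
Product: 17 (3R,4aS,8aS)-3,4a,8,8-tetramethyloctahydronaphthalene-1,4-dione
Conditions: NaOMe (cat.), MeOH, rt
Reagents that add atoms: none
Why: Base-mediated epimerisation through the C5 and C8 enolates should deliver the thermodynamic isomer, the trans-decalin (5α-H) with equatorial 8α-methyl, because an 8β-methyl would be syn-diaxial to the C10 methyl; C10 is quaternary and cannot epimerise.

**Step 10**
Reactants: 17 (3R,4aS,8aS)-3,4a,8,8-tetramethyloctahydronaphthalene-1,4-dione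
Product: 18 (2R,4R,4aS,8aS)-4-hydroxy-2,5,5,8a-tetramethyloctahydronaphthalen-1(2H)-one
Conditions: NaBH4 (1.0 equiv), MeOH/THF, −20 → 0 °C
Reagents that add atoms: none
Why: Hydride reduction should distinguish the ketones sterically (C9 is flanked by quaternary C10 and the C8 methine) and attack C6 from the α face, because the β face is covered by the syn-axial C4β and C10 methyls, giving the axial 6β-alcohol.

**Step 11**
Reactants: 18 (2R,4R,4aS,8aS)-4-hydroxy-2,5,5,8a-tetramethyloctahydronaphthalen-1(2H)-one
Product: 19 (1R,2R,4R,4aS,8aS)-1-ethenyl-2,5,5,8a-tetramethyldecahydronaphthalene-1,4-diol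
Conditions: anhydrous CeCl3, vinylmagnesium bromide (excess), THF, −78 → 0 °C; aq NH4Cl
Reagents that add atoms: vinylmagnesium bromide, C=C[Mg]Br
Why: Organocerium 1,2-addition suppresses enolisation of the hindered ketone; the vinyl group should enter equatorially on the β face, anti to the C8 methyl as in additions to 2,2,6-trimethylcyclohexanone, avoiding the syn-axial H5α/H7α of the α trajectory and giving the axial 9α-hydroxyl.

**Step 12**
Reactants: 19 (1R,2R,4R,4aS,8aS)-1-ethenyl-2,5,5,8a-tetramethyldecahydronaphthalene-1,4-diol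
Product: 20 (1R,3R,4R,4aS,8aS)-4-ethenyl-4-hydroxy-3,4a,8,8-tetramethyldecahydronaphthalen-1-yl acetate
Conditions: Ac2O, DMAP (cat.), pyridine, 40 °C
Reagents that add atoms: acetic anhydride, CC(=O)OC(C)=O
Why: DMAP-catalysed acylation esterifies only the secondary 6β-alcohol; the tertiary allylic C9 alcohol between two substituted carbons should not react.

**Step 13**
Reactants: 20 (1R,3R,4R,4aS,8aS)-4-ethenyl-4-hydroxy-3,4a,8,8-tetramethyldecahydronaphthalen-1-yl acetate; 21 3-bromofuran-2(5H)-one
Product: 23 (1R,3R,4R,4aS,8aS)-4-hydroxy-3,4a,8,8-tetramethyl-4-[2-(2-oxo-2,5-dihydrofuran-3-yl)ethyl]decahydronaphthalen-1-yl acetate (CNP0205088.1), via B-alkyl-9-BBN borane 22 (not isolated)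
Conditions: 9-BBN, THF, 0 °C → rt; then 21, Pd(dppf)Cl2 (cat.), AsPh3 (cat.), K3PO4 (aq), DMF/THF, rt
Reagents that add atoms: none
Why: Anti-Markovnikov hydroboration of the monosubstituted alkene and B-alkyl Suzuki–Miyaura coupling of 22 with the α-bromobutenolide form C12–C13 at room temperature under phosphate base that should spare the acetate and the lactone; no stereocentre is involved.

**Compound list**
1 | (+)-3-carene, (1S,6R)-3,7,7-trimethylbicyclo[4.1.0]hept-3-ene | CC1=CC[C@@H]2[C@H](C1)C2(C)C | starting material
2 | secondary ozonide (1,2,4-trioxolane) of 1 | CC12C[C@H]3[C@@H](CC(OO1)O2)C3(C)C | intermediate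
3 | 2-[(1R,3S)-2,2-dimethyl-3-(2-oxopropyl)cyclopropyl]acetaldehyde | O=CC[C@@H]1[C@H](CC(C)=O)C1(C)C | intermediate
4 | 1-[(1R,5R)-3-hydroxy-6,6-dimethylbicyclo[3.1.0]hexan-2-yl]ethan-1-one (C2/C3 epimers) | CC(=O)C1C(O)C[C@@H]2[C@H]1C2(C)C | intermediate
5 | 1-[(1S,5R)-6,6-dimethylbicyclo[3.1.0]hex-2-en-2-yl]ethan-1-one | CC(=O)C1=CC[C@@H]2[C@H]1C2(C)C | intermediate
6 | lithium 1-[(1S,5R)-6,6-dimethylbicyclo[3.1.0]hexan-2-ylidene]ethan-1-olate | CC(O[Li])=C1CC[C@@H]2[C@H]1C2(C)C | intermediate
7 | 1-[(1S,2S,5R)-2,6,6-trimethylbicyclo[3.1.0]hexan-2-yl]ethan-1-one | CC(=O)[C@@]1(C)CC[C@@H]2[C@H]1C2(C)C | intermediate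
8 | 1-[(1S,2R)-2-(2-bromopropan-2-yl)-1-methylcyclopentyl]ethan-1-one | CC(=O)[C@@]1(C)CCC[C@H]1C(C)(C)Br | intermediate
9 | 1-[(1S)-1-methyl-2-(propan-2-ylidene)cyclopentyl]ethan-1-one | CC(=O)[C@@]1(C)CCCC1=C(C)C | intermediate
10 | lithium 1-[(1S)-1-methyl-2-(propan-2-ylidene)cyclopentyl]ethen-1-olate | C=C(O[Li])[C@@]1(C)CCCC1=C(C)C | intermediate
11 | 1-[(1S)-1-methyl-2-(propan-2-ylidene)cyclopentyl]pent-4-en-1-one | C=CCCC(=O)[C@@]1(C)CCCC1=C(C)C | intermediate
12 | lithium 1-[(1S)-1-methyl-2-(propan-2-ylidene)cyclopentyl]penta-1,4-dien-1-olate | C=CCC=C(O[Li])[C@@]1(C)CCCC1=C(C)C | intermediate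
13 | 2-methyl-1-[(1S)-1-methyl-2-(propan-2-ylidene)cyclopentyl]pent-4-en-1-one (C2 epimers) | C=CCC(C)C(=O)[C@@]1(C)CCCC1=C(C)C | intermediate
14 | 4,5-dihydroxy-2-methyl-1-[(1S)-1-methyl-2-(propan-2-ylidene)cyclopentyl]pentan-1-one | OCC(O)CC(C)C(=O)[C@@]1(C)CCCC1=C(C)C | intermediate
15 | 3-methyl-4-[(1S)-1-methyl-2-(propan-2-ylidene)cyclopentyl]-4-oxobutanal (C3 epimers) | O=CCC(C)C(=O)[C@@]1(C)CCCC1=C(C)C | intermediate
16 | (4aS)-3,4a,8,8-tetramethyloctahydronaphthalene-1,4-dione (C3/C8a epimers) | O=C1CC(C)C(=O)[C@@]2(C)CCCC(C)(C)C12 | intermediate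
17 | (3R,4aS,8aS)-3,4a,8,8-tetramethyloctahydronaphthalene-1,4-dione | O=C1C[C@@H](C)C(=O)[C@@]2(C)CCCC(C)(C)[C@H]12 | intermediate
18 | (2R,4R,4aS,8aS)-4-hydroxy-2,5,5,8a-tetramethyloctahydronaphthalen-1(2H)-one | O[C@@H]1C[C@@H](C)C(=O)[C@@]2(C)CCCC(C)(C)[C@H]12 | intermediate
19 | (1R,2R,4R,4aS,8aS)-1-ethenyl-2,5,5,8a-tetramethyldecahydronaphthalene-1,4-diol | O[C@@H]1C[C@@H](C)[C@](O)(C=C)[C@@]2(C)CCCC(C)(C)[C@H]12 | intermediate
20 | (1R,3R,4R,4aS,8aS)-4-ethenyl-4-hydroxy-3,4a,8,8-tetramethyldecahydronaphthalen-1-yl acetate | CC(=O)O[C@@H]1C[C@@H](C)[C@](O)(C=C)[C@@]2(C)CCCC(C)(C)[C@H]12 | intermediate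
21 | 3-bromofuran-2(5H)-one | O=C1OCC=C1Br | starting material
22 | B-alkyl-9-BBN borane from 20 (boron on C12) | CC(=O)O[C@@H]1C[C@@H](C)[C@](O)(CCB3C4CCCC3CCC4)[C@@]2(C)CCCC(C)(C)[C@H]12 | intermediate
23 | (1R,3R,4R,4aS,8aS)-4-hydroxy-3,4a,8,8-tetramethyl-4-[2-(2-oxo-2,5-dihydrofuran-3-yl)ethyl]decahydronaphthalen-1-yl acetate (6β-acetoxy-9α-hydroxy labdane with α-substituted butenolide) | CC(=O)O[C@@H]1C[C@@H](C)[C@](O)(CCC2=CCOC2=O)[C@@]2(C)CCCC(C)(C)[C@H]12 | target

**Total step count:** 13
**Longest linear sequence:** 13 steps (1 → 23; 21 is purchased)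

**Steps most likely to fail**

Step 8 (proposed new method). The cascade may stall after ring B closure by ene-type proton loss from the C4 cation, the 1,4-dicarbonyl may cyclodehydrate to a furan, or a shift other than that of C3 may compete. The fallback sets out from 15 and comes back at 16, and separates the two events into reactions of known type. 15 would first be cyclised with Me2AlCl (CH2Cl2, −78 °C), a Lewis acid that also scavenges the proton and therefore stops at the type-I carbonyl-ene product (3aS)-7-hydroxy-3a,5-dimethyl-7a-(prop-1-en-2-yl)octahydro-4H-inden-4-one F1, which is isolated. F1 would then be treated with a protic acid (TsOH or formic acid, CH2Cl2, 0 °C → rt), so that Markovnikov protonation of the isopropenyl group triggers the Wagner–Meerwein ring expansion and semipinacol hydride shift to 16.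

Step 4. Protonation may occur at the cyclopropane carbon next to the quaternary centre (leading to the 3-isopropylidene isomer), the elimination may run towards the methyl groups, or the cation may be captured by the ketone enol. The fallback sets out from 7 and comes back at 8. Mercury(II) trifluoroacetate (CH2Cl2, 0 °C; aq NaCl) would open the cyclopropane with the bulky electrophile at the less hindered CH carbon and oxygen at the tertiary carbon, giving 1-[(1S,2R)-3-(chloromercurio)-2-(2-hydroxypropan-2-yl)-1-methylcyclopentyl]ethan-1-one F2. Radical demercuration with Bu3SnH (THF, rt) would give 1-[(1S,2R)-2-(2-hydroxypropan-2-yl)-1-methylcyclopentyl]ethan-1-one F3. F3 would be converted with HBr (AcOH, 0 °C) into the tertiary bromide 8 and eliminated as in step 4.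

Step 11. The vinyl nucleophile may attack axially from the α face (wrong C9 configuration) or merely enolise the ketone. The fallback sets out from 18 and comes back at 19, and delivers the oxygen from the α face instead of the carbon from the β face. Wittig methylenation (Ph3PCH3Br, KOt-Bu, toluene, 90 °C) would give (1R,3R,4aS,8aS)-3,4a,8,8-tetramethyl-4-methylidenedecahydronaphthalen-1-ol F4. Peracid epoxidation (mCPBA, NaHCO3, CH2Cl2, 0 °C) from the α face, away from the axial C10 methyl, would give the 9α,11-spiro-epoxide 3,4a,8,8-tetramethylspiro[decahydronaphthalene-4,2'-oxiran]-1-ol F5. Excess dimethylsulfonium methylide (Me3SI, n-BuLi, THF, −10 °C → rt) would open F5 at C11 and eliminate to the one-carbon-homologated allylic alcohol 19.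

**Further compounds**
F1 | step 8 | (3aS)-7-hydroxy-3a,5-dimethyl-7a-(prop-1-en-2-yl)octahydro-4H-inden-4-one (epimers at C5, C7, C7a) | C=C(C)C12CCC[C@]1(C)C(=O)C(C)CC2O
F2 | step 4 | 1-[(1S,2R)-3-(chloromercurio)-2-(2-hydroxypropan-2-yl)-1-methylcyclopentyl]ethan-1-one (mercury trans to the hydroxypropyl group) | CC(=O)[C@@]1(C)CC[C@H]([Hg]Cl)[C@H]1C(C)(C)O
F3 | step 4 | 1-[(1S,2R)-2-(2-hydroxypropan-2-yl)-1-methylcyclopentyl]ethan-1-one | CC(=O)[C@@]1(C)CCC[C@H]1C(C)(C)O
F4 | step 11 | (1R,3R,4aS,8aS)-3,4a,8,8-tetramethyl-4-methylidenedecahydronaphthalen-1-ol | O[C@@H]1C[C@@H](C)C(=C)[C@@]2(C)CCCC(C)(C)[C@H]12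
F5 | step 11 | 3,4a,8,8-tetramethylspiro[decahydronaphthalene-4,2'-oxiran]-1-ol (epoxide oxygen α, 6β-OH) | O[C@@H]1C[C@@H](C)[C@]3(CO3)[C@@]2(C)CCCC(C)(C)[C@H]12
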